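- Follow the salt. The runs are read thus: each recharge of spent carrier takes up one salt from the second phase, and each recharged carrier turns one starting material into target, so target counts salt spent while salt is the limiting reagent.

common to all: starting material 46 mM (in portions, 3); spent carrier 6.9 mM
- oak: salt in the second phase 22 mM; run made earlier; portions every 10 min
- birch: salt in the second phase 59 mM; run made earlier; portions every 10 min
- maple: salt in the second phase 140 mM; run made earlier; portions every 10 min
- delta: salt in the second phase 20.0 mM; the portions of starting material follow each other after 10 min, the first at the start; time 2.5 h; volume of the second phase over the first 1.0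
- alpha: salt in the second phase 60.0 mM; the portions of starting material follow each other after 10 min, the first at the start; time 2.5 h; volume of the second phase over the first 1.0
- eta: salt in the second phase 200 mM; the portions of starting material follow each other after 10 min, the first at the start; time 2.5 h; volume of the second phase over the first 1.0

| run | time / min | target / % |
|---|---|---|
| oak | 10.0 | 5.8 |
| oak | 25.0 | 16.1 |
| oak | 50.0 | 26.9 |
| oak | 80.0 | 35.9 |
| oak | 120 | 41.5 |
| birch | 20.0 | 30.4 |
| birch | 40.0 | 56.1 |
| birch | 60.0 | 72.1 |
| birch | 80.0 | 82.6 |
| birch | 120 | 82.5 |
| maple | 20.0 | 48.6 |
| maple | 40.0 | 83.6 |
| maple | 60.0 | 73.2 |
| maple | 80.0 | 58.3 |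
| maple | 120 | 35.6 |

(readings scatter by 0.3 percentage points)

- charges count per volume of the first phase; a concentration in a rate is the amount of a species over the volume of its own phase; every rate counts per litre of the first phase
- the earlier runs hold the two phases in the same ratio of volumes as the flask asked about
- a reading or a percentage of target counts all its forms, free or not
- the concentration of target that is asked is that of its free form alone
- "hardly changes" means that all values lie within two and a half points (for a concentration: within two and a half percent of the largest)

* [target] (only what is free in solution, in the first phase) at the end for delta, alpha, eta, in this order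
* how the row runs (rises, then falls / rises all the way / falls, then rises / hardly changes / falls all the way)

- First instants: each portion of 15.3 mM outnumbers the 6.9 mM of spent carrier, so in oak the carrier has to turn over more than once to consume a portion. Oak has c(salt) = 22 mM against 46 mM of starting material, which caps oak's target at 47.8% of the charge.
- Middle: after the last portion, the gap between that cap and oak's reading shrinks roughly by a constant factor per time, a pseudo-first-order fall in salt. From 50.0 min to 120 min the gap gives the salt decade time, the time in which unspent salt falls by one power of ten at 6.9 mM of carrier: 135 min, as a reading.
- End of delta: 2.5 h is 1.11 decades, which on this reckoning leaves 7.70% of the salt. My reckoning for delta is therefore 18.5 mM of target.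
- End with salt above the charge: maple's reading falls from 58.3% to 35.6% between 80.0 min and 120 min, as a reading a decade in 187 min. Carried to 2.5 h, that fall multiplies maple's last reading by 0.691, which puts maple near 11.3 mM, my figure for eta.
- Alpha resembles birch, which reads 38.0 mM at 120 min. Staying flat puts alpha at that figure and falling at maple's pace puts it at 26.2 mM, and my estimate is the middle, 32.1 mM.
- The forecast gives 17 mM, 34 mM and 8.5 mM, with the row running rises, then falls, holding that “recharging limits the rate” at low salt. My reckoning stands above it for delta and eta, and below it for alpha.
- The flasks give 18.3 mM, 31.1 mM and 10.1 mM, and the row runs rises, then falls.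

    spent carrier + salt in the second phase ⇌ fresh carrier + spent salt in the second phase (K = 7.70, k = 0.0440 L mol⁻¹ s⁻¹)
    starting material + fresh carrier → target + spent carrier (k = 0.610 L mol⁻¹ s⁻¹)
    crystals ⇌ target, rate k3*(cs3 - [target]) while solid is left; crystals form when [target] > cs3 (solubility = 36.0 mM, k = 0.00650 s⁻¹)
    target + fresh carrier → over-reaction product + fresh carrier (k = 0.0310 L mol⁻¹ s⁻¹)

- In delta at 0.600 h, fresh carrier has a half-life of 0.51 min against starting material, far shorter than the 0.41 h of spent carrier by the forward recharge. In delta, spent carrier is the resting state, at 98.2% of the catalyst at 0.750 h, and dissolved target's half-life by over-reaction, 44 h at 0.600 h, is longer than the 2.5 h of the run. The decade time puts delta's salt at 7.70% at the end, and 6.9% stands there. In alpha at 0.333 h it gives 71.1%, while 74.3% stands, with spent carrier at 84.1%.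

The numbers in the tables are simulated for substances that don't exist; noise was put on by code.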